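**Plan**
- Retrosynthesis first masks both quinones as 2,5-dimethoxyarenes, then saturates nothing further and cuts the two identical bonds between ring carbon C1 of each ring and succinate C2 and C3.
- Enabling feature: each ring hangs by its C1 (the ring carbon between the C6 carbonyl and C2–H) on one of the adjacent carbons C2/C3 of a single C4 diester, so one 2,3-dibromobutenedioate can accept two copies of one aryl nucleophile.
- Forward: 2,6-dibromo-4-methoxyphenol is methylated, geranylated and borylated; dibromomaleic acid is esterified; a twofold Suzuki–Miyaura coupling joins the three pieces. No ring is formed in the route; both six-membered rings come from the arene.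
- The electron-poor C=C is then reduced with Mg/MeOH and the two quinones are unmasked last with (NH4)2Ce(NO3)6.
- Stereochemistry: the E-olefins come unchanged from geranyl bromide; the meso (2R,3S) pair of centres comes from methoxide equilibration of the diester, driven by crystallisation.

Key step: step 5

Assumption: the S,R descriptors on two constitutionally identical halves define the meso diastereomer, so only relative configuration has to be controlled; compounds 1, 3 and 9 are taken as purchasable.

**Route**

Step 1
Reactants: 1 2,6-dibromo-4-methoxyphenol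
Product: 2 1,3-dibromo-2,5-dimethoxybenzene
Conditions: MeI, K2CO3, DMF, 40 °C
Reagents that add atoms: iodomethane, CI
Why: Williamson ether synthesis; the acidic 2,6-dibromophenol is fully deprotonated by K2CO3 and the phenoxide should be methylated by SN2 attack on MeI despite the two ortho bromines.

Step 2
Reactants: 2 1,3-dibromo-2,5-dimethoxybenzene; 3 geranyl bromide
Product: 6 1-bromo-3-geranyl-2,5-dimethoxybenzene, via (3-bromo-2,5-dimethoxyphenyl)lithium 4 (not isolated), via (3-bromo-2,5-dimethoxyphenyl)copper 5 (not isolated)
Conditions: n-BuLi (1.0 equiv), THF, −78 °C; CuBr·SMe2 (1.0 equiv), −78 → −40 °C; then 3, −40 → 0 °C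
Reagents that add atoms: none
Why: Bromine–lithium exchange stops after one of the two equivalent C–Br bonds (a second exchange would need an aryl dianion), and Li-to-Cu transmetalation followed by copper-mediated allylic substitution at the primary carbon of geranyl bromide should give the linear product with the E-olefin retained.

Step 3
Reactants: 6 1-bromo-3-geranyl-2,5-dimethoxybenzene
Product: 8 2-(3-geranyl-2,5-dimethoxyphenyl)-4,4,5,5-tetramethyl-1,3,2-dioxaborolane, via (3-geranyl-2,5-dimethoxyphenyl)lithium 7 (not isolated)
Conditions: n-BuLi (1.1 equiv), THF, −78 °C; iPrOBpin, −78 °C → rt; H2O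
Reagents that add atoms: 2-isopropoxy-4,4,5,5-tetramethyl-1,3,2-dioxaborolane, CC(C)OB1OC(C)(C)C(C)(C)O1
Why: Lithiation–borylation; bromine–lithium exchange at −78 °C is much faster than deprotonation of the benzylic/allylic CH2, and the aryllithium should add to the borate and expel isopropoxide to give the pinacol boronate.

Step 4
Reactants: 9 2,3-dibromomaleic acid
Product: 10 dimethyl 2,3-dibromomaleate
Conditions: MeOH, H2SO4 (cat.), reflux
Reagents that add atoms: methanol, CO
Why: Fischer esterification; the vinylic bromides are inert to acidic methanol and any anhydride formed on heating is reopened and esterified.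

Step 5
Reactants: 10 dimethyl 2,3-dibromomaleate; 8 2-(3-geranyl-2,5-dimethoxyphenyl)-4,4,5,5-tetramethyl-1,3,2-dioxaborolane (2.4 equiv)
Product: 12 dimethyl 2,3-bis(3-geranyl-2,5-dimethoxyphenyl)maleate, via monoaryl bromomaleate 11 (not isolated)
Conditions: Pd(OAc)2 (5 mol %), SPhos (10 mol %), K3PO4 (4 equiv), PhMe/H2O (20:1), 80 °C, under argon
Reagents that add atoms: none
Why: Twofold Suzuki–Miyaura cross-coupling: zerovalent palladium bearing the biaryl phosphine inserts into one vinylic C–Br bond of 10, the phosphate-activated boronate 8 transfers its aryl group and reductive elimination gives bromide 11, which passes through the same cycle again to give 12. The closest known reaction type is the twofold Suzuki arylation of 2,3-dibromomaleic esters, dibromomaleimides and related vicinal dibromo-enoates. No ring is closed and no stereocentre is formed; the two new bonds are aryl C1–C2 and aryl C1–C3 of the C4 diester, and the olefin geometry of 12 is of no consequence because the double bond is reduced in step 6. The step needs complete double coupling ahead of protodeboronation of 8, loss of bromide to the alkyne and hydroxide attack on the β-bromo-enoate. The substrate secures this because both C–Br bonds are electron-poor and add quickly, palladium and the remaining bromine are cis after the first insertion so anti β-bromide elimination is disfavoured, and each aryl group carries only one ortho substituent. The nearly anhydrous phosphate base, the bulky electron-rich ligand and the excess of 8 are chosen to push the second, more hindered coupling to completion.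

Step 6
Reactants: 12 dimethyl 2,3-bis(3-geranyl-2,5-dimethoxyphenyl)maleate
Product: 13 dimethyl 2,3-bis(3-geranyl-2,5-dimethoxyphenyl)succinate (meso/racemic mixture)
Conditions: Mg turnings (10 equiv), MeOH/THF (4:1), 0 °C → rt; aq. NH4Cl
Reagents that add atoms: none
Why: Dissolving-metal conjugate reduction (Mg/MeOH) by electron transfer to the aryl-conjugated enedioate and protonation by methanol, which should leave the isolated trisubstituted geranyl olefins and the aryl ethers untouched; the two new stereocentres form without control and are corrected in step 7.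

Step 7
Reactants: 13 dimethyl 2,3-bis(3-geranyl-2,5-dimethoxyphenyl)succinate (meso/racemic mixture)
Product: 14 dimethyl meso-(2R,3S)-2,3-bis(3-geranyl-2,5-dimethoxyphenyl)succinate
Conditions: NaOMe (1 equiv), MeOH/THF, 60 °C; cool and crystallise; mother liquor re-equilibrated
Reagents that add atoms: none
Why: Thermodynamic epimerisation through the ester enolates, in which the meso isomer (both aryl groups and both ester groups anti at once) is expected to be the more stable and less soluble diastereomer, so its crystallisation should drain the equilibrium (crystallisation-induced diastereomer transformation) and set both stereocentres.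

Step 8
Reactants: 14 dimethyl meso-(2R,3S)-2,3-bis(3-geranyl-2,5-dimethoxyphenyl)succinate
Product: 15 dimethyl meso-(2R,3S)-2,3-bis(5-geranyl-3,6-dioxocyclohexa-1,4-dien-1-yl)succinate (target)
Conditions: (NH4)2Ce(NO3)6 (5 equiv), MeCN/H2O (2:1), 0 °C, 15 min; neutral work-up
Reagents that add atoms: water, O
Why: Oxidative demethylation of p-dimethoxyarenes by ceric ammonium nitrate (two one-electron oxidations per ring, ipso attack of water, loss of methanol), whose brief cold acidic conditions should spare the trisubstituted olefins, the methyl esters and the base-sensitive α-stereocentres.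

**Compound list**
1 | 2,6-dibromo-4-methoxyphenol | COc1cc(Br)c(O)c(Br)c1 | starting material
2 | 1,3-dibromo-2,5-dimethoxybenzene | COc1cc(Br)c(OC)c(Br)c1 | intermediate
3 | geranyl bromide, (2E)-1-bromo-3,7-dimethylocta-2,6-diene | CC(C)=CCC/C(C)=C/CBr | starting material
4 | (3-bromo-2,5-dimethoxyphenyl)lithium | COc1cc(Br)c(OC)c([Li])c1 | intermediate
5 | (3-bromo-2,5-dimethoxyphenyl)copper | COc1cc(Br)c(OC)c([Cu])c1 | intermediate
6 | 1-bromo-3-[(2E)-3,7-dimethylocta-2,6-dien-1-yl]-2,5-dimethoxybenzene | COc1cc(Br)c(OC)c(C/C=C(\C)CCC=C(C)C)c1 | intermediate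
7 | (3-geranyl-2,5-dimethoxyphenyl)lithium | COc1cc(C/C=C(\C)CCC=C(C)C)c(OC)c([Li])c1 | intermediate
8 | 2-(3-geranyl-2,5-dimethoxyphenyl)-4,4,5,5-tetramethyl-1,3,2-dioxaborolane | COc1cc(C/C=C(\C)CCC=C(C)C)c(OC)c(c1)B1OC(C)(C)C(C)(C)O1 | intermediate
9 | 2,3-dibromomaleic acid, (2Z)-2,3-dibromobut-2-enedioic acid | OC(=O)/C(Br)=C(/Br)C(=O)O | starting material
10 | dimethyl 2,3-dibromomaleate | COC(=O)/C(Br)=C(/Br)C(=O)OC | intermediate
11 | dimethyl 2-bromo-3-(3-geranyl-2,5-dimethoxyphenyl)maleate (ester groups cis) | COC(=O)/C(Br)=C(/c1cc(OC)cc(C/C=C(\C)CCC=C(C)C)c1OC)C(=O)OC | intermediate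
12 | dimethyl 2,3-bis(3-geranyl-2,5-dimethoxyphenyl)maleate (ester groups cis) | COC(=O)/C(c1cc(OC)cc(C/C=C(\C)CCC=C(C)C)c1OC)=C(/c1cc(OC)cc(C/C=C(\C)CCC=C(C)C)c1OC)C(=O)OC | intermediate
13 | dimethyl 2,3-bis(3-geranyl-2,5-dimethoxyphenyl)succinate, mixture of meso and racemic diastereomers | COC(=O)C(c1cc(OC)cc(C/C=C(\C)CCC=C(C)C)c1OC)C(C(=O)OC)c1cc(OC)cc(C/C=C(\C)CCC=C(C)C)c1OC | intermediate
14 | dimethyl meso-(2R,3S)-2,3-bis(3-geranyl-2,5-dimethoxyphenyl)succinate | COC(=O)[C@H](c1cc(OC)cc(C/C=C(\C)CCC=C(C)C)c1OC)[C@@H](C(=O)OC)c1cc(OC)cc(C/C=C(\C)CCC=C(C)C)c1OC | intermediate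
15 | dimethyl meso-(2R,3S)-2,3-bis{5-[(2E)-3,7-dimethylocta-2,6-dien-1-yl]-3,6-dioxocyclohexa-1,4-dien-1-yl}butanedioate (CNP0183145.1) | COC(=O)[C@H](C1=CC(=O)C=C(C/C=C(\C)CCC=C(C)C)C1=O)[C@@H](C(=O)OC)C1=CC(=O)C=C(C/C=C(\C)CCC=C(C)C)C1=O | target

**Totals**
Total step count: 8. Longest linear sequence: 7 steps (steps 1, 2, 3, 5, 6, 7, 8); step 4 is a one-step side branch.

**Steps most likely to fail**

Step 5. The coupling may stall after the first arylation, the boronate may protodeboronate, or the acyclic dibromo-enoate may be consumed by bromide elimination or by base attack before both aryl groups are installed. The fallback sets out from 8 and replaces the acyclic linchpin by purchasable 2,3-dibromo-1-methylmaleimide (CN1C(=O)C(Br)=C(Br)C1=O), whose ring cannot collapse to an alkyne and whose twofold Suzuki arylation is firmly established. Coupling under the same Pd(OAc)2/SPhos/K3PO4 conditions should give 3,4-bis(3-geranyl-2,5-dimethoxyphenyl)-1-methylmaleimide F1. Hydrolysis with KOH in aqueous ethanol and acidification should close the diacid to 2,3-bis(3-geranyl-2,5-dimethoxyphenyl)maleic anhydride F2. Opening with NaOMe in MeOH gives the sodium salt of the monomethyl ester, methyl hydrogen 2,3-bis(3-geranyl-2,5-dimethoxyphenyl)maleate F3, which is alkylated in the same flask with MeI in DMF, and the route is rejoined at 12.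

Step 7. The thermodynamic preference for the meso diester may be too small, and the lipophilic geranyl chains may prevent selective crystallisation, so the equilibration may not converge. The fallback sets out from 13 and moves the separation to the diacid. Saponification with KOH in aqueous MeOH/THF and acidification with HCl gives 2,3-bis(3-geranyl-2,5-dimethoxyphenyl)succinic acid as the diastereomer mixture F4. From this the strongly hydrogen-bonded meso-(2R,3S)-2,3-bis(3-geranyl-2,5-dimethoxyphenyl)succinic acid F5 is expected to crystallise, if necessary as its bis(dicyclohexylammonium) salt. Esterification with trimethylsilyldiazomethane in PhMe/MeOH at 0 °C is neutral and should not epimerise, and it returns to the route at 14.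

Step 8. The tetravalent cerium oxidant may attack the trisubstituted olefins or cause oxidative dimerisation, and the product quinone may tautomerise during work-up. The fallback sets out from 14 and splits the oxidation into two mild operations. Anodic methoxylation in MeOH (graphite anode, LiClO4, 2,6-lutidine, 0 °C, constant current, undivided cell) oxidises only the electron-rich arenes. It should give the bis(quinone bisketal) dimethyl meso-(2R,3S)-2,3-bis(5-geranyl-3,3,6,6-tetramethoxycyclohexa-1,4-dien-1-yl)succinate F6. Hydrolysis with dilute HCl in aqueous acetone at 0 °C → rt releases both quinones and arrives at 15.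

**Further compounds**
F1 | step 5 | 3,4-bis(3-geranyl-2,5-dimethoxyphenyl)-1-methylmaleimide | CN1C(=O)C(c2cc(OC)cc(C/C=C(\C)CCC=C(C)C)c2OC)=C(c2cc(OC)cc(C/C=C(\C)CCC=C(C)C)c2OC)C1=O
F2 | step 5 | 2,3-bis(3-geranyl-2,5-dimethoxyphenyl)maleic anhydride | O=C1OC(=O)C(c2cc(OC)cc(C/C=C(\C)CCC=C(C)C)c2OC)=C1c3cc(OC)cc(C/C=C(\C)CCC=C(C)C)c3OC
F3 | step 5 | methyl hydrogen 2,3-bis(3-geranyl-2,5-dimethoxyphenyl)maleate (sodium salt in the flask) | COC(=O)/C(c1cc(OC)cc(C/C=C(\C)CCC=C(C)C)c1OC)=C(/c1cc(OC)cc(C/C=C(\C)CCC=C(C)C)c1OC)C(=O)O
F4 | step 7 | 2,3-bis(3-geranyl-2,5-dimethoxyphenyl)succinic acid, mixture of meso and racemic diastereomers | OC(=O)C(c1cc(OC)cc(C/C=C(\C)CCC=C(C)C)c1OC)C(C(=O)O)c1cc(OC)cc(C/C=C(\C)CCC=C(C)C)c1OC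
F5 | step 7 | meso-(2R,3S)-2,3-bis(3-geranyl-2,5-dimethoxyphenyl)succinic acid | OC(=O)[C@H](c1cc(OC)cc(C/C=C(\C)CCC=C(C)C)c1OC)[C@@H](C(=O)O)c1cc(OC)cc(C/C=C(\C)CCC=C(C)C)c1OC
F6 | step 8 | dimethyl meso-(2R,3S)-2,3-bis(5-geranyl-3,3,6,6-tetramethoxycyclohexa-1,4-dien-1-yl)succinate | COC(=O)[C@H](C1=CC(OC)(OC)C=C(C/C=C(\C)CCC=C(C)C)C1(OC)OC)[C@@H](C(=O)OC)C1=CC(OC)(OC)C=C(C/C=C(\C)CCC=C(C)C)C1(OC)OC
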